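The readings were generated by integration for substances that don't exist, noise included.

The delta run has the X and Z of the flask you are asked about but less E, 5.1 µM, so start there and work with the fraction left. The X not made into D is 14.0 % at 10.0 min and still 7.00 % at 60.0 min, so you should ask what becomes of Z.

all flasks: X 0.10 M; Z 0.01 mol%
- epsilon: E 7.6 µM; the very flask that is asked about, followed so far
- delta: E 5.1 µM; run made earlier
- flask: E 7.6 µM

| run | time / min | D / % | X / % |
|---|---|---|---|
| epsilon | 2.00 | 66 | 34 |
| epsilon | 4.00 | 76 | 18 |
| epsilon | 5.00 | 82 | 17 |
| epsilon | 8.00 | 86 | 9 |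
| epsilon | 10.0 | 89 | 16 |
| delta | 10.0 | 86 | 11 |
| delta | 20.0 | 94 | 6 |
| delta | 30.0 | 96 | 12 |
| delta | 40.0 | 92 | 10 |
| delta | 50.0 | 93 | 6 |
| delta | 60.0 | 93 | 6 |

(scatter of a reading: 2 percentage points)

- apparent order in Z when 50 % of the X are converted (percent change of the rate of making D for one percent more Z charged)

Z is charged at 10.0 µM and E at 7.6 µM in the flask. Suppose each E takes one Z. The flask then has a survivor share of 24.0 %, one minus [E]/[Z] as charged; for the delta run it is 49.0 %. With the loss fixed by [E] and the rate taken as proportional to free Z, extra Z adds wholly to the survivors, so once E is spent the order in Z at fixed [X] is one over that share, 4.17.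

Now turn the question round: on this supposition an order of 1 needs no Z lost by 50 % conversion. You can reckon that moment from D at 2.00 min in the epsilon run, taking first-order decay: about 1.29 min. D in that run reads 89 % at 10.0 min, later than that moment and above the 66 % at 2.00 min, so I take it that part of the loss comes after that moment and commit to an order a little above 1.

The forecast says 0.8: “No run varies Z, so I guess slightly under 1”.

The flask gives 1.2, at a conversion of 50 % reached after 1.17 min.

    X + Z → D + Z, rate k1*[X]^3*[Z]/(1 + ([X]/Kh1)^3) (45.0 mM, k = 1.10 × 10⁶ L³ mol⁻³ s⁻¹)
    Z + E → L (k = 410 L mol⁻¹ s⁻¹)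

That order lies under 4.17, and in the flask Z is 51.4 % of its charge at 0.100 h, later than that conversion. E is the limiting reagent of the step into L: at 10.0 h E stands at 0 % and Z at 24.0 %, the survivor share of 24.0 %. For the delta run, with less E, the same subtraction reckons more Z, 49.0 % of its charge.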